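In ring B of the target (B1 quaternary, B2, B3=B4 with a methyl on B4, B5 carbinol carbon, B6), the fully substituted B1, bonded to the methyl-bearing quaternary carbon of cyclopentane ring A, lies directly across from B4. This 1,4-pattern about the B3=B4 alkene is cut back to isoprene and an α-substituted acrolein: one catalyst-controlled [4+2] cycloaddition forms B1–B2 and B5–B6, closes ring B and sets the B1 centre beside the ring-A quaternary centre installed earlier. The dienophile is an acrolein whose 2-position carries the 1-methylcyclopentyl unit with the adjacent ring ketone, the future methylidene-bearing carbon, masked as a dioxolane; the formyl carbon is later reduced to the B1 methyl and B5 is oxygenated afterwards.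

Key step: step 7

Assumption: the sense of induction of both asymmetric catalysts is taken from their accepted models (the (S)-phosphinooxazoline ligand gives (S)-2-allyl-2-methylcycloalkanones; the (S)-oxazaborolidinium ion, holding a 2-substituted s-trans acrolein by a formyl C–H···O contact, exposes the face that leads here to the (1S)-cycloadduct), so the (R)-ligand and the (S)-oxazaborolidine are specified.

Step 1
Reactants: 1 methyl 2-oxocyclopentane-1-carboxylate; 2 allyl alcohol
Product: 3 prop-2-en-1-yl 2-oxocyclopentane-1-carboxylate (racemic, labile α-centre)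
Conditions: 2 (3 equiv), 4-(dimethylamino)pyridine (0.2 equiv), toluene, reflux, 4 Å molecular sieves to trap MeOH
Reagents that add atoms: none
Why: Transesterification of an enolisable β-keto ester, which runs through the acylketene or the acylpyridinium species and is driven to the allyl ester by continuous removal of methanol; the α-stereocentre is labile and of no consequence.

Step 2
Reactants: 3 prop-2-en-1-yl 2-oxocyclopentane-1-carboxylate
Product: 4 prop-2-en-1-yl 1-methyl-2-oxocyclopentane-1-carboxylate (racemic)
Conditions: MeI, K2CO3, acetone, 45 °C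
Reagents that add atoms: iodomethane, CI
Why: Carbonate removes the doubly activated α-hydrogen and the enolate is C-methylated by iodomethane (SN2 alkylation of a β-keto ester), the racemic quaternary centre being erased in the next step.

Step 3
Reactants: 4 prop-2-en-1-yl 1-methyl-2-oxocyclopentane-1-carboxylate
Product: 5 (2R)-2-methyl-2-(prop-2-en-1-yl)cyclopentan-1-one
Conditions: Pd2(dba)3 (2.5 mol%), (R)-4-tert-butyl-2-[2-(diphenylphosphanyl)phenyl]-4,5-dihydro-1,3-oxazole (6.5 mol%), THF, 25 °C
Reagents that add atoms: none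
Why: Decarboxylative asymmetric allylic alkylation (Tsuji type), in which zerovalent palladium ionises the allyl ester, loss of CO2 leaves a prochiral palladium enolate common to both enantiomers of 4, and C–C bond formation inside the chiral P,N-ligand sphere sets the quaternary centre of ring A, the (R)-ligand being chosen because the (S)-ligand is known to give (S)-2-allyl-2-methylcycloalkanones.

Step 4
Reactants: 5 (2R)-2-methyl-2-(prop-2-en-1-yl)cyclopentan-1-one
Product: 6 (6R)-6-methyl-6-(prop-2-en-1-yl)-1,4-dioxaspiro[4.4]nonane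
Conditions: ethylene glycol, p-TsOH·H2O (cat.), benzene, reflux, Dean–Stark trap
Reagents that add atoms: ethylene glycol, OCCO
Why: Acid-catalysed ketalisation driven by azeotropic removal of water masks the ketone for the ozonolysis, Lewis-acid and hydrazine steps ahead, and the fully substituted ring-A centre cannot epimerise.

Step 5
Reactants: 6 (6R)-6-methyl-6-(prop-2-en-1-yl)-1,4-dioxaspiro[4.4]nonane
Product: 8 2-[(6R)-6-methyl-1,4-dioxaspiro[4.4]nonan-6-yl]acetaldehyde, via secondary ozonide 7 (not isolated)
Conditions: O3, CH2Cl2, −78 °C; then PPh3, −78 °C → rt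
Reagents that add atoms: ozone, [O-][O+]=O
Why: Ozonolysis with reductive work-up, in which 1,3-dipolar cycloaddition of ozone to the only alkene, rearrangement to the secondary ozonide and reduction by PPh3 give the aldehyde one carbon shorter, while the ketal, which has no acetal C–H, is inert.

Step 6
Reactants: 8 2-[(6R)-6-methyl-1,4-dioxaspiro[4.4]nonan-6-yl]acetaldehyde
Product: 10 2-[(6R)-6-methyl-1,4-dioxaspiro[4.4]nonan-6-yl]prop-2-enal, via Mannich base 9 (not isolated)
Conditions: CH2=NMe2+ I− (Eschenmoser's salt), Et3N, CH2Cl2, rt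
Reagents that add atoms: N,N-dimethylmethyleneiminium iodide, C=[N+](C)C.[I-]
Why: α-Methylenation of an aldehyde by a Mannich reaction with the preformed iminium salt followed by base-induced (E1cB) loss of dimethylamine from the β-amino aldehyde, a sequence that cannot touch the quaternary ring-A centre.

Step 7
Reactants: 10 2-[(6R)-6-methyl-1,4-dioxaspiro[4.4]nonan-6-yl]prop-2-enal; 11 isoprene
Product: 12 (1S)-4-methyl-1-[(6R)-6-methyl-1,4-dioxaspiro[4.4]nonan-6-yl]cyclohex-3-ene-1-carbaldehyde
Conditions: (S)-3,3-diphenyl-1-(2-methylphenyl)tetrahydro-1H,3H-pyrrolo[1,2-c][1,3,2]oxazaborole from (S)-α,α-diphenylprolinol (20 mol%), HN(SO2CF3)2 (18 mol%), 11 (10 equiv), CH2Cl2, −78 → −20 °C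
Reagents that add atoms: none
Why: The N-protonated oxazaborolidine is a chiral Lewis acid that binds the formyl oxygen of 10 syn to the formyl hydrogen, a formyl C–H···O contact to the ring oxygen holding the s-trans enal over one C-phenyl group, and isoprene then adds to the uncovered face in a concerted, asynchronous [4+2] cycloaddition in which the B5–B6 bond (diene CH2 next to the methyl-bearing carbon onto the β-carbon) runs ahead of B1–B2. The closest known reaction type is the oxazaborolidinium-catalysed enantioselective Diels–Alder reaction of 2-methyl- and 2-bromoacrolein with isoprene, and ketal-bearing dienophiles such as quinone monoketals are known to survive these catalysts, which is why the acid is kept below the oxazaborolidine loading so that no free HN(SO2CF3)2 remains. Ring B is closed by an intermolecular [4+2] cycloaddition that forms B1–B2 and B5–B6 in one step and leaves the B3=B4 alkene. The new stereocentre B1 is set under reagent control by the (S)-configured catalyst, whose model predicts attack on the enal face that gives (1S)-12, while the ring-A quaternary centre, fixed in step 3, is a bystander whose own bias may help or oppose. The step needs facial selectivity at B1 and para regioselectivity: the first rests on the catalyst, the second on the 2-methyl group of isoprene, whose larger terminal coefficient pairs with the Lewis-acid-activated β-carbon. Because the ring-A centre is already in place, attack on the wrong face, like the minor enantiomer carried over from step 3, gives a diastereomer of 12 that chromatography should remove.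

Step 8
Reactants: 12 (1S)-4-methyl-1-[(6R)-6-methyl-1,4-dioxaspiro[4.4]nonan-6-yl]cyclohex-3-ene-1-carbaldehyde
Product: 14 (6R)-6-[(1R)-1,4-dimethylcyclohex-3-en-1-yl]-6-methyl-1,4-dioxaspiro[4.4]nonane, via hydrazone 13 (not isolated)
Conditions: N2H4·H2O, KOH, diethylene glycol, 130 °C, then 200 °C
Reagents that add atoms: none
Why: Wolff–Kishner reduction (Huang-Minlon procedure), in which the non-enolisable neopentyl aldehyde condenses with hydrazine and the hydrazone anion loses N2 at 200 °C to leave the B1 methyl, under basic conditions that the ketal, the trisubstituted alkene and both quaternary centres tolerate (the descriptor at B1 changes only through the priority rules).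

Step 9
Reactants: 14 (6R)-6-[(1R)-1,4-dimethylcyclohex-3-en-1-yl]-6-methyl-1,4-dioxaspiro[4.4]nonane
Product: 15 (5S)-2,5-dimethyl-5-[(6R)-6-methyl-1,4-dioxaspiro[4.4]nonan-6-yl]cyclohex-2-en-1-ol (both epimers at the carbinol carbon B5)
Conditions: SeO2 (0.5 equiv), t-BuOOH (3 equiv, decane solution), CH2Cl2, 0 °C → rt
Reagents that add atoms: selenium dioxide, O=[Se]=O; tert-butyl hydroperoxide, CC(C)(C)OO
Why: Selenium dioxide allylic oxidation (ene reaction at B3=B4 followed by [2,3]-sigmatropic shift of the allylic seleninic acid) returns the alkene to B3=B4 and puts oxygen on the ring CH2 attached to the more substituted alkene carbon, B5, in line with the established site preference for 1-methylcyclohexenes, the neopentyl B2 being at the wrong terminus and hindered; the configuration at B5 is not controlled here and does not need to be.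

Step 10
Reactants: 15 (5S)-2,5-dimethyl-5-[(6R)-6-methyl-1,4-dioxaspiro[4.4]nonan-6-yl]cyclohex-2-en-1-ol
Product: 16 (5S)-2,5-dimethyl-5-[(6R)-6-methyl-1,4-dioxaspiro[4.4]nonan-6-yl]cyclohex-2-en-1-one
Conditions: activated MnO2 (excess), CH2Cl2, rt
Reagents that add atoms: none
Why: Heterogeneous MnO2 oxidation is selective for allylic alcohols and converges both B5 epimers on one enone under neutral conditions that spare the ketal.

Step 11
Reactants: 16 (5S)-2,5-dimethyl-5-[(6R)-6-methyl-1,4-dioxaspiro[4.4]nonan-6-yl]cyclohex-2-en-1-one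
Product: 17 (1S,5S)-2,5-dimethyl-5-[(6R)-6-methyl-1,4-dioxaspiro[4.4]nonan-6-yl]cyclohex-2-en-1-ol
Conditions: (R)-1-methyl-3,3-diphenyltetrahydro-1H,3H-pyrrolo[1,2-c][1,3,2]oxazaborole (0.3 equiv), BH3·SMe2 (0.7 equiv), THF, −30 °C; MeOH, then aqueous work-up
Reagents that add atoms: none
Why: Corey–Bakshi–Shibata reduction, in which the ketone binds the catalyst boron anti to its larger α-methylalkenyl arm and hydride is delivered within the complex from the N-bound borane, so that the (R)-catalyst should give the (S)-carbinol at B5 (hydroxyl cis to ring A) under reagent control and with 1,2-selectivity.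

Step 12
Reactants: 17 (1S,5S)-2,5-dimethyl-5-[(6R)-6-methyl-1,4-dioxaspiro[4.4]nonan-6-yl]cyclohex-2-en-1-ol
Product: 18 (2R)-2-[(1S,5S)-5-hydroxy-1,4-dimethylcyclohex-3-en-1-yl]-2-methylcyclopentan-1-one
Conditions: pyridinium p-toluenesulfonate (0.2 equiv), acetone/H2O (5:1), 50 °C
Reagents that add atoms: water, O
Why: Mild acid-catalysed ketal hydrolysis through the oxocarbenium ion releases the cyclopentanone, the buffered acid being too weak to ionise the secondary allylic alcohol, so B5 keeps its configuration.

Step 13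
Reactants: 18 (2R)-2-[(1S,5S)-5-hydroxy-1,4-dimethylcyclohex-3-en-1-yl]-2-methylcyclopentan-1-one
Product: 19 (1S,5S)-2,5-dimethyl-5-[(1S)-1-methyl-2-methylidenecyclopentyl]cyclohex-2-en-1-ol
Conditions: Ph3PCH3Br (6 equiv), KOt-Bu (6 equiv), toluene, 25 → 100 °C
Reagents that add atoms: methyltriphenylphosphonium bromide, C[P+](c1ccccc1)(c1ccccc1)c1ccccc1.[Br-]
Why: Wittig methylenation with a large excess of ylide at elevated temperature, the usual answer to a hindered ketone, in which the first equivalent of base turns the hydroxyl into an inert alkoxide and the ketone has no epimerisable α-stereocentre.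

Step 14
Reactants: 20 caffeic acid
Product: 22 (2E)-3-[3,4-bis(tert-butyldimethylsilyloxy)phenyl]prop-2-enoic acid, via tris-silyl derivative 21 (not isolated)
Conditions: TBSCl (3.3 equiv), imidazole (7 equiv), DMF, rt; then AcOH/THF/H2O, rt
Reagents that add atoms: tert-butyldimethylsilyl chloride, CC(C)(C)[Si](C)(C)Cl
Why: Exhaustive silylation followed by selective hydrolysis of the silyl ester, which dilute acetic acid cleaves while aryl silyl ethers stay on, gives the catechol-protected acid with the E-alkene untouched.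

Step 15
Reactants: 19 (1S,5S)-2,5-dimethyl-5-[(1S)-1-methyl-2-methylidenecyclopentyl]cyclohex-2-en-1-ol; 22 (2E)-3-[3,4-bis(tert-butyldimethylsilyloxy)phenyl]prop-2-enoic acid
Product: 23 (1S,5S)-2,5-dimethyl-5-[(1S)-1-methyl-2-methylidenecyclopentyl]cyclohex-2-en-1-yl (2E)-3-[3,4-bis(tert-butyldimethylsilyloxy)phenyl]prop-2-enoate
Conditions: DCC (1.5 equiv), 4-(dimethylamino)pyridine (0.3 equiv), CH2Cl2, 0 °C → rt
Reagents that add atoms: none
Why: Steglich esterification, in which DCC activates the acid as its O-acylisourea and the pyridine catalyst relays the acyl group to the secondary allylic alcohol, acylation at oxygen leaving the B5 configuration as it is.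

Step 16
Reactants: 23 (1S,5S)-2,5-dimethyl-5-[(1S)-1-methyl-2-methylidenecyclopentyl]cyclohex-2-en-1-yl (2E)-3-[3,4-bis(tert-butyldimethylsilyloxy)phenyl]prop-2-enoate
Product: 24 (1S,5S)-2,5-dimethyl-5-[(1S)-1-methyl-2-methylidenecyclopentyl]cyclohex-2-en-1-yl (2E)-3-(3,4-dihydroxyphenyl)prop-2-enoate (CNP0268865.1)
Conditions: Bu4NF (2.5 equiv), AcOH (3 equiv), THF, 0 °C
Reagents that add atoms: none
Why: Fluoride-mediated desilylation cleaves the two aryl silyl ethers quickly at 0 °C (strong Si–F bond, phenoxide as leaving group), acetic acid buffering the phenoxides so that neither the allylic ester nor the catechol should suffer.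

Compound list

1 | methyl 2-oxocyclopentane-1-carboxylate | COC(=O)C1CCCC1=O | starting material
2 | allyl alcohol | C=CCO | starting material
3 | prop-2-en-1-yl 2-oxocyclopentane-1-carboxylate | C=CCOC(=O)C1CCCC1=O | intermediate
4 | prop-2-en-1-yl 1-methyl-2-oxocyclopentane-1-carboxylate (racemic) | C=CCOC(=O)C1(C)CCCC1=O | intermediate
5 | (2R)-2-methyl-2-(prop-2-en-1-yl)cyclopentan-1-one | O=C1CCC[C@]1(C)CC=C | intermediate
6 | (6R)-6-methyl-6-(prop-2-en-1-yl)-1,4-dioxaspiro[4.4]nonane | O1CCOC12CCC[C@]2(C)CC=C | intermediate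
7 | 3-{[(6R)-6-methyl-1,4-dioxaspiro[4.4]nonan-6-yl]methyl}-1,2,4-trioxolane (secondary ozonide) | O1CCOC12CCC[C@]2(C)CC3OCOO3 | intermediate (not isolated)
8 | 2-[(6R)-6-methyl-1,4-dioxaspiro[4.4]nonan-6-yl]acetaldehyde | O1CCOC12CCC[C@]2(C)CC=O | intermediate
9 | 3-(dimethylamino)-2-[(6R)-6-methyl-1,4-dioxaspiro[4.4]nonan-6-yl]propanal (Mannich base) | O1CCOC12CCC[C@]2(C)C(CN(C)C)C=O | intermediate (not isolated)
10 | 2-[(6R)-6-methyl-1,4-dioxaspiro[4.4]nonan-6-yl]prop-2-enal | O1CCOC12CCC[C@]2(C)C(=C)C=O | intermediate
11 | isoprene | C=CC(C)=C | starting material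
12 | (1S)-4-methyl-1-[(6R)-6-methyl-1,4-dioxaspiro[4.4]nonan-6-yl]cyclohex-3-ene-1-carbaldehyde | O1CCOC12CCC[C@]2(C)[C@@]1(C=O)CC=C(C)CC1 | intermediate
13 | hydrazone of 12 | O1CCOC12CCC[C@]2(C)[C@@]1(C=NN)CC=C(C)CC1 | intermediate (not isolated)
14 | (6R)-6-[(1R)-1,4-dimethylcyclohex-3-en-1-yl]-6-methyl-1,4-dioxaspiro[4.4]nonane | O1CCOC12CCC[C@]2(C)[C@@]1(C)CC=C(C)CC1 | intermediate
15 | (5S)-2,5-dimethyl-5-[(6R)-6-methyl-1,4-dioxaspiro[4.4]nonan-6-yl]cyclohex-2-en-1-ol (epimers at the carbinol carbon) | O1CCOC12CCC[C@]2(C)[C@@]1(C)CC=C(C)C(O)C1 | intermediate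
16 | (5S)-2,5-dimethyl-5-[(6R)-6-methyl-1,4-dioxaspiro[4.4]nonan-6-yl]cyclohex-2-en-1-one | O1CCOC12CCC[C@]2(C)[C@@]1(C)CC=C(C)C(=O)C1 | intermediate
17 | (1S,5S)-2,5-dimethyl-5-[(6R)-6-methyl-1,4-dioxaspiro[4.4]nonan-6-yl]cyclohex-2-en-1-ol | O1CCOC12CCC[C@]2(C)[C@@]1(C)CC=C(C)[C@@H](O)C1 | intermediate
18 | (2R)-2-[(1S,5S)-5-hydroxy-1,4-dimethylcyclohex-3-en-1-yl]-2-methylcyclopentan-1-one | O=C1CCC[C@]1(C)[C@@]1(C)CC=C(C)[C@@H](O)C1 | intermediate
19 | (1S,5S)-2,5-dimethyl-5-[(1S)-1-methyl-2-methylidenecyclopentyl]cyclohex-2-en-1-ol | C=C1CCC[C@]1(C)[C@@]1(C)CC=C(C)[C@@H](O)C1 | intermediate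
20 | caffeic acid | OC(=O)/C=C/c1ccc(O)c(O)c1 | starting material
21 | tert-butyldimethylsilyl (2E)-3-[3,4-bis(tert-butyldimethylsilyloxy)phenyl]prop-2-enoate | CC(C)(C)[Si](C)(C)OC(=O)/C=C/c1ccc(O[Si](C)(C)C(C)(C)C)c(O[Si](C)(C)C(C)(C)C)c1 | intermediate (not isolated)
22 | (2E)-3-[3,4-bis(tert-butyldimethylsilyloxy)phenyl]prop-2-enoic acid | OC(=O)/C=C/c1ccc(O[Si](C)(C)C(C)(C)C)c(O[Si](C)(C)C(C)(C)C)c1 | intermediate
23 | (1S,5S)-2,5-dimethyl-5-[(1S)-1-methyl-2-methylidenecyclopentyl]cyclohex-2-en-1-yl (2E)-3-[3,4-bis(tert-butyldimethylsilyloxy)phenyl]prop-2-enoate | C=C1CCC[C@]1(C)[C@@]1(C)CC=C(C)[C@@H](OC(=O)/C=C/c2ccc(O[Si](C)(C)C(C)(C)C)c(O[Si](C)(C)C(C)(C)C)c2)C1 | intermediate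
24 | (1S,5S)-2,5-dimethyl-5-[(1S)-1-methyl-2-methylidenecyclopentyl]cyclohex-2-en-1-yl (2E)-3-(3,4-dihydroxyphenyl)prop-2-enoate | C=C1CCC[C@]1(C)[C@@]1(C)CC=C(C)[C@@H](OC(=O)/C=C/c2ccc(O)c(O)c2)C1 | target

Total step count: 16. Longest linear sequence: 15 steps (steps 1–13, 15 and 16; step 14 is a one-step side branch).

Steps most likely to fail

Step 7. The cycloaddition may be slow because the dienophile carbon that becomes B1 sits next to a fully substituted, ketal-flanked carbon. Facial selectivity may erode if the bias of the ring-A stereocentre opposes the catalyst. The catalyst may also lose activity by binding to the dioxolane oxygens. The fallback no longer insists on one face. The B1 epimer of the adduct differs from 12 only in which arm of B1 holds the alkene, so it can reach the same enone by oxygenating the alkene CH, which in that epimer is B5, and not an allylic CH2. Setting out from 10, cycloaddition with isoprene under the enantiomeric oxazaborolidinium catalyst (from (R)-α,α-diphenylprolinol, the pairing that would then be matched), or under Me2AlCl with separation of the epimers, gives (1R)-4-methyl-1-[(6R)-6-methyl-1,4-dioxaspiro[4.4]nonan-6-yl]cyclohex-3-ene-1-carbaldehyde F1. Wolff–Kishner reduction through its hydrazone F2 gives (6R)-6-[(1S)-1,4-dimethylcyclohex-3-en-1-yl]-6-methyl-1,4-dioxaspiro[4.4]nonane F3. Hydroboration–oxidation (BH3·THF, then NaOH/H2O2) places the hydroxyl on the less substituted alkene carbon to give (5S)-2,5-dimethyl-5-[(6R)-6-methyl-1,4-dioxaspiro[4.4]nonan-6-yl]cyclohexan-1-ol F4. Swern oxidation gives the corresponding (5S)-2,5-dimethylcyclohexan-1-one F5. TMSCl/Et3N in hot DMF under equilibrating conditions gives the more substituted trimethylsilyl enol ether F6, and Saegusa–Ito dehydrogenation (Pd(OAc)2, MeCN) comes back to the route at 16.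

Step 11. The hydride has to enter from the ring face that carries the axial B1 methyl, so substrate bias may override the catalyst and give the B5 epimer or a mixture. The fallback uses that bias and corrects it by inversion. Setting out from 16, 1,2-reduction under substrate control (i-Bu2AlH, toluene, −78 °C) should favour the alcohol with the hydroxyl trans to ring A, (1R,5S)-2,5-dimethyl-5-[(6R)-6-methyl-1,4-dioxaspiro[4.4]nonan-6-yl]cyclohex-2-en-1-ol F7. Mitsunobu reaction with 4-nitrobenzoic acid (PPh3, DIAD, THF) inverts B5 to give the (1S,5S)-4-nitrobenzoate F8, and methanolysis (K2CO3, MeOH) comes back to the route at 17.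

Step 13. The bulky ylide may fail to add to a carbonyl flanked by two adjacent quaternary carbons, enolisation at the ring-A CH2 next to the carbonyl may compete, and the ketone may be masked by reversible addition of the B5 alkoxide. The fallback is a Peterson olefination with a smaller, less basic nucleophile. Setting out from 18, Me3SiCH2Li with anhydrous CeCl3 (excess, THF, −78 → 0 °C) adds to the ketone to give the β-hydroxysilane, (1S,5S)-5-{(1R)-2-hydroxy-1-methyl-2-[(trimethylsilyl)methyl]cyclopentyl}-2,5-dimethylcyclohex-2-en-1-ol F9, and KH in THF triggers elimination of silanolate to come back to the route at 19.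

Further compounds

F1 | step 7 | (1R)-4-methyl-1-[(6R)-6-methyl-1,4-dioxaspiro[4.4]nonan-6-yl]cyclohex-3-ene-1-carbaldehyde | O1CCOC12CCC[C@]2(C)[C@]1(C=O)CC=C(C)CC1
F2 | step 7 | hydrazone of F1 | O1CCOC12CCC[C@]2(C)[C@]1(C=NN)CC=C(C)CC1
F3 | step 7 | (6R)-6-[(1S)-1,4-dimethylcyclohex-3-en-1-yl]-6-methyl-1,4-dioxaspiro[4.4]nonane | O1CCOC12CCC[C@]2(C)[C@]1(C)CC=C(C)CC1
F4 | step 7 | (5S)-2,5-dimethyl-5-[(6R)-6-methyl-1,4-dioxaspiro[4.4]nonan-6-yl]cyclohexan-1-ol (carbinol and methyl-bearing ring carbons unassigned) | O1CCOC12CCC[C@]2(C)[C@]1(C)CC(O)C(C)CC1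
F5 | step 7 | (5S)-2,5-dimethyl-5-[(6R)-6-methyl-1,4-dioxaspiro[4.4]nonan-6-yl]cyclohexan-1-one (methyl-bearing α-carbon unassigned) | O1CCOC12CCC[C@]2(C)[C@]1(C)CC(=O)C(C)CC1
F6 | step 7 | {[(5S)-2,5-dimethyl-5-[(6R)-6-methyl-1,4-dioxaspiro[4.4]nonan-6-yl]cyclohex-1-en-1-yl]oxy}trimethylsilane | O1CCOC12CCC[C@]2(C)[C@]1(C)CC(O[Si](C)(C)C)=C(C)CC1
F7 | step 11 | (1R,5S)-2,5-dimethyl-5-[(6R)-6-methyl-1,4-dioxaspiro[4.4]nonan-6-yl]cyclohex-2-en-1-ol | O1CCOC12CCC[C@]2(C)[C@@]1(C)CC=C(C)[C@H](O)C1
F8 | step 11 | (1S,5S)-2,5-dimethyl-5-[(6R)-6-methyl-1,4-dioxaspiro[4.4]nonan-6-yl]cyclohex-2-en-1-yl 4-nitrobenzoate | O1CCOC12CCC[C@]2(C)[C@@]1(C)CC=C(C)[C@@H](OC(=O)c3ccc(cc3)[N+](=O)[O-])C1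
F9 | step 13 | (1S,5S)-5-{(1R)-2-hydroxy-1-methyl-2-[(trimethylsilyl)methyl]cyclopentyl}-2,5-dimethylcyclohex-2-en-1-ol (carbinol carbon of ring A unassigned) | C[Si](C)(C)CC1(O)CCC[C@]1(C)[C@@]1(C)CC=C(C)[C@@H](O)C1
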